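A loss count of 0.182 describes the chains of this flask after their top: it is the natural logarithm of monomer in chains at 5.00 min over that at 20.0 min, the turnovers of the chain stock, and as a reading it carries the scatter.

the same everywhere: free monomer 22 mM (fed, over 1.0 min); initiator 33 µM

| run | protic impurity | remark | time |
|---|---|---|---|
| elm | 22 mM | the very flask that is asked about, followed so far; the fed solution adds 0.20 times the starting volume |  |
| flask | 22.0 mM | the fed solution adds 0.20 times the starting volume | 1.5 h |

- elm (time / min: monomer in chains / %, free monomer / %): 1.33: 20, 71; 2.50: 34, 51; 5.00: 36, 30; 10.0: 32, 13; 20.0: 30, 2

(each reading ± 1.5 percentage points)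

- charges are per starting volume, the dose included; the dosed solution carries all of it
- the earlier runs were read with a standard deviation of 1.5 percentage points

- time, not beyond 1.5 h, at which the flask holds most monomer in chains
- the amount of monomer in chains, in percent of the free monomer charged, at that time

The readings of this flask form a ladder. On the fastest rung stands the dose, 1.0 min long, with chains at 34% by 2.50 min and 36% by 5.00 min. Next comes free monomer, whose late readings give a half-life of 3.84 min. Slowest is the chain stock, with 57.0 min at the pace of the count, longer than free monomer lasts.  The reckoning here puts the top of this flask near 5.00 min. Assuming, untested by these readings, that the count stops with the free monomer, read at 2% at 20.0 min, it puts this flask near 30% at 1.5 h.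

The forecast gives 36.5% at 0.067 h: “Later times only decline, unless the decay stalls, and nothing regrows.”

The flask reaches 34.0% at 0.0920 h, and it already holds 33.6% at 0.0736 h, so the top is flat and the forecast's time lies early on it.

    initiator → 2 initiating radical (k = 0.0116 /s)
    2 growing radical → dead chain (k = 8.00 × 10⁶ /M/s)
    free monomer + initiating radical → growing radical + monomer in chains (k = 2.90 × 10⁵ /M/s)
    protic impurity + free monomer → quenched substrate (k = 0.0807 /M/s)
    free monomer + growing radical → monomer in chains + growing radical, rate k5*[growing radical]*[free monomer] (k = 29400 /M/s)
    free monomer + monomer in chains → side product (k = 0.139 /M/s)

Taking away 2 growing radical → dead chain lifts the top of this flask from 34.0% to 99.1%, the largest single effect among the changes tried. From the computed top, the count gives 28.3% at 1.5 h, and the flask holds 26.7%. Taking free monomer + monomer in chains → side product as the loss behind the count, whose rate goes with free monomer, the neighbour flask with 5.5 mM of free monomer has a quarter of the exposure to free monomer if the half-life holds, so its count is 0.0456. From its top of 43.3% that gives 41.4% at 1.5 h, and the computed flask ends at 41.0%.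

The numbers in the tables were computed with constants of no real substance; noise was put on by code.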